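The route rests on making the C8–C15 bond last. In the target, quaternary C8 is tied through the C15 methylene to C16, which carries the exocyclic C17 methylene and sits on the tertiary carbinol C13 of ring C. A 2-(trimethylsilylmethyl)allyl group on C13 can therefore add through its terminal alkene carbon to C8 of a ring-B enal. That single intramolecular Hosomi–Sakurai step closes ring D, creates the C8 quaternary centre and the C6 stereocentre, and leaves the C16=C17 alkene. Its precursor 27 carries rings A–C, the 19,10-lactone, the 3,12-diacetate, a 13-O-silyl ether and the C6=C8 enal, and is assembled from a quinone-monoketal Diels–Alder adduct.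

Key step: step 20

Remark 1: gibberellane numbering is used (C7 on C6, C19 lactone carbonyl on C4, C17 exocyclic methylene); "face of H9" and "face of C10" refer to the two faces of ring C.
Remark 2: a C13 ketone beside the C6=C8 enal would be a vinylogous 1,3-dicarbonyl and would be deprotonated, not attacked, by a vinylmetal. The side chain is therefore added to C13 while ring B is still six-membered, the enal is unveiled afterwards, and O13 enters the key step as its trimethylsilyl ether.
Remark 3: centres that are mixtures and are erased later (acetal carbon and C4 in 9–12, C3 in 13–18, C7/C8 in 24–25) are left open in the SMILES. C12 in 7–18 is drawn as the expected convex-face epimer and is reset in step 12.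

Step 1
Reactants: 1 but-3-en-2-one
Product: 2 2-(triethylsilyloxy)buta-1,3-diene
Conditions: TESOTf, Et3N, Et2O, 0 °C
Reagents that add atoms: triethylsilyl trifluoromethanesulfonate, CC[Si](CC)(CC)OS(=O)(=O)C(F)(F)F
Why: Silyl enol ether formation: amine-mediated enolisation of the methyl ketone toward CH3 and O-silylation by the silyl triflate should give the 2-silyloxydiene; no stereocentre is formed.

Step 2
Reactants: 2 2-(triethylsilyloxy)buta-1,3-diene; 3 4,4-dimethoxycyclohexa-2,5-dien-1-one
Product: 4 cis-fused B/C adduct (C10 enone; C7 dimethyl ketal; C13 silyl enol ether)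
Conditions: chiral o-tolyl-oxazaborolidinium triflimide (Corey type, 20 mol %, enantiomer chosen for the shown sense), CH2Cl2, −78 to −40 °C
Reagents that add atoms: none
Why: Catalytic enantioselective Diels–Alder reaction of a quinone monoketal: the nucleophilic diene terminus C14 bonds to the β-carbon C8 ("para" orientation, silyloxy carbon C13 1,3 to C8), suprafacial addition makes H8 and H9 cis, and the chiral cation selects the enone face and so fixes C9 (and the temporary centre C8).

Step 3
Reactants: 4 cis-fused B/C adduct; 5 but-3-en-1-ylmagnesium bromide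
Product: 6 C10 tertiary alcohol (butenyl cis to H9)
Conditions: 5, CeCl3, THF, −78 °C
Reagents that add atoms: none
Why: Carbonyl 1,2-addition of an organocerium (Imamoto) reagent: cerium suppresses enolisation at C9 and conjugate addition, and the nucleophile should enter on the convex face of the cis-fused bicycle (face of H9), which sets C10 with C1 cis to H9 and O10 on the other face.

Step 4
Reactants: 6 C10 tertiary alcohol
Product: 7 C13 ketone with 12-O-triethylsilyl group
Conditions: mCPBA, NaHCO3, CH2Cl2, −20 to 0 °C
Reagents that add atoms: m-chloroperoxybenzoic acid, OOC(=O)c1cccc(Cl)c1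
Why: Rubottom oxidation: the peracid epoxidises the silyl enol ether far faster than the other alkenes and 1,4-silyl migration gives the α-silyloxy ketone with oxygen placed at C12 by the Diels–Alder regiochemistry; the C12 centre (convex-face attack expected) is provisional and is reset in step 12.

Step 5
Reactants: 7 C13 ketone with 12-O-triethylsilyl group; 8 ethyl prop-1-en-1-yl ether
Product: 9 C10 O-(2-bromo-1-ethoxypropyl) acetal
Conditions: 8, NBS, 2,6-lutidine, CH2Cl2, −40 to 0 °C
Reagents that add atoms: N-bromosuccinimide, O=C1CCC(=O)N1Br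
Why: Ueno–Stork bromoacetalisation: the bromonium ion of the enol ether is captured by the only free (tertiary) hydroxyl while lutidine protects the allylic ketal; the two new centres are mixtures that vanish in steps 6–8.

Step 6
Reactants: 9 C10 O-(2-bromo-1-ethoxypropyl) acetal
Product: 10 cis-fused 2-ethoxy-3-methyloxolane (C4–C5 bond formed)
Conditions: Bu3SnH, AIBN, benzene, 80 °C, slow addition
Reagents that add atoms: none
Why: Ueno–Stork 5-exo-trig radical cyclisation: the O10 tether delivers the secondary radical to C5, so the new C4–C5 bond is cis to O10 and H5 ends anti to O10, and the C6 radical is reduced by the stannane.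

Step 7
Reactants: 10 cis-fused 2-ethoxy-3-methyloxolane
Product: 12 γ-lactone aldehyde (19,10-lactone; C3 aldehyde), via lactone ozonide 11 (not isolated)
Conditions: O3 (excess), CH2Cl2–EtOAc, −78 to −20 °C; then PPh3
Reagents that add atoms: ozone, [O-][O+]=O
Why: Ozonolysis of the terminal alkene combined with ozone oxidation of the acetal C–H of the 2-ethoxyoxolane to the lactone (Deslongchamps acetal ozonation); the dimethyl ketal has no acetal hydrogen, the silyl ether and ketone are inert, and the phosphine reduces the ozonide to the C3 aldehyde.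

Step 8
Reactants: 12 γ-lactone aldehyde
Product: 13 ring-A aldol product (3-hydroxy; both C3 epimers)
Conditions: t-BuOK (0.3 equiv), t-BuOH–THF, 0 °C
Reagents that add atoms: none
Why: Intramolecular aldol addition (6-enolexo) of the lactone enolate at C4 to the C3 aldehyde under reversible alkoxide conditions: the three-carbon tether from C10 allows bonding on one face only, which fixes the quaternary C4, whereas C3 should form as a mixture that converges in steps 11–12.

Step 9
Reactants: 13 ring-A aldol product; 14 (2-bromoallyl)trimethylsilane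
Product: 17 C13 carbinol bearing the 3-(trimethylsilyl)prop-1-en-2-yl group, via vinyllithium 15 (not isolated), via organocerium 16 (not isolated)
Conditions: 14, t-BuLi (2 equiv), Et2O, −78 °C; CeCl3, THF, −78 °C; then 13 (reagent in excess), −78 °C
Reagents that add atoms: none
Why: Bromine–lithium exchange, transmetalation and 1,2-addition of the vinylcerium reagent (Imamoto conditions, lactone and ketal spared): in the locked cis-fused B/C system the axial C10 covers one face of the C13 carbonyl, so the reagent should enter from the convex face of H9 and set C13 with O13 on the face of C10 and the side chain cis to H9.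

Step 10
Reactants: 17 C13 carbinol with 12-O-triethylsilyl group
Product: 18 3,12,13-triol
Conditions: PPTS, MeOH, 0 °C to rt
Reagents that add atoms: none
Why: Acid-catalysed methanolysis of the secondary triethylsilyl ether; in methanol the dimethyl ketal only exchanges with solvent, and the allylsilane and tertiary alcohol tolerate the weak pyridinium acid.

Step 11
Reactants: 18 3,12,13-triol
Product: 19 3,12-dione (13-hydroxy)
Conditions: Dess–Martin periodinane, NaHCO3, CH2Cl2, rt
Reagents that add atoms: none
Why: Dess–Martin oxidation of both secondary alcohols while the tertiary C13 carbinol is inert; the C3 epimers and the provisional C12 centre converge to one diketone.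

Step 12
Reactants: 19 3,12-dione
Product: 20 3β,12α,13-triol
Conditions: K-Selectride, THF, −78 °C; aq. NH4Cl
Reagents that add atoms: none
Why: Selectride reduction (equatorial hydride delivery by a bulky borohydride): at C3 this should give the axial 3β-alcohol anti to the lactone carbonyl, and at C12 the axial trajectory is closed by the syn-axial C10 of the locked cis-fused system, so hydride arrives from the H9 face and O12 ends cis to O13 (12α).

Step 13
Reactants: 20 3β,12α,13-triol
Product: 21 3,12-diacetate
Conditions: Ac2O, Et3N, DMAP, CH2Cl2, rt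
Reagents that add atoms: acetic anhydride, CC(=O)OC(C)=O
Why: DMAP-catalysed acetylation of the two secondary alcohols; the tertiary C13 hydroxyl should stay free under these mild conditions.

Step 14
Reactants: 21 3,12-diacetate
Product: 22 C7 ketone
Conditions: PPTS, acetone–H2O, 40 °C
Reagents that add atoms: water, O
Why: Acid-catalysed hydrolysis of the dimethyl ketal with a weak pyridinium acid that leaves acetates, lactone and allylsilane intact.

Step 15
Reactants: 22 C7 ketone
Product: 23 C7=C8 trimethylsilyl enol ether with 13-O-trimethylsilyl group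
Conditions: TMSCl, NaI, Et3N, MeCN, rt
Reagents that add atoms: chlorotrimethylsilane, C[Si](C)(C)Cl
Why: Thermodynamic silyl enol ether formation with iodotrimethylsilane made in situ: the more substituted C7=C8 enol ether is favoured over C6=C7, and the tertiary hydroxyl is silylated at the same time.

Step 16
Reactants: 23 C7=C8 trimethylsilyl enol ether
Product: 24 8-hydroxy-7-ketone (13-O-trimethylsilyl)
Conditions: DMDO, wet acetone, −20 to 0 °C
Reagents that add atoms: dimethyldioxirane, CC1(C)OO1
Why: Rubottom-type oxidation: the silyl enol ether is epoxidised much faster than the 1,1-disubstituted allylsilane alkene, and the silyloxy epoxide should collapse in the wet medium to the tertiary C8 α-ketol (configuration irrelevant) while the tertiary silyl ether on O13 is kept.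

Step 17
Reactants: 24 8-hydroxy-7-ketone
Product: 25 7,8-diol
Conditions: NaBH4, MeOH–THF, −20 °C
Reagents that add atoms: none
Why: Borohydride reduction of the only ketone gives the 7,8-diol (either C7 epimer serves); acetates and lactone are untouched at low temperature.

Step 18
Reactants: 25 7,8-diol
Product: 26 seco keto-aldehyde (C8 ketone; C7 aldehyde)
Conditions: NaIO4, THF–pH 7 buffer, 0 °C to rt
Reagents that add atoms: none
Why: Malaprade glycol cleavage: periodate cleaves the C7–C8 diol to the C7 aldehyde and the C8 ketone and does not touch alkenes or the allylsilane.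

Step 19
Reactants: 26 seco keto-aldehyde
Product: 27 ring-B C6=C8 enal (3,12-diacetate; 13-O-trimethylsilyl; allylsilane on C13)
Conditions: Bn2NH·CF3CO2H, benzene, 50 °C
Reagents that add atoms: none
Why: Amine-salt-mediated intramolecular aldol condensation (5-enolexo): the enamine of the C7 aldehyde attacks the C8 ketone through C6 and dehydration gives the tetrasubstituted enal, the buffered weakly acidic medium avoiding β-elimination of the lactone oxygen at C10.

Step 20
Reactants: 27 ring-B C6=C8 enal
Product: 29 3,12-di-O-acetyl C7 aldehyde with rings A–D, via silyl ether aldehyde 28 (not isolated)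
Conditions: EtAlCl2 (3 equiv), CH2Cl2, −78 to −40 °C; then 1 M HCl–THF, 0 °C
Reagents that add atoms: none
Why: EtAlCl2 binds the aldehyde oxygen and makes C8 electrophilic; the terminal alkene carbon C15 of the allylsilane attacks C8, the β-silyl cation at C16 loses Me3Si to leave the C16=C17 methylene, and the aluminium enolate is protonated at C6 on work-up, which also hydrolyses the tertiary O–SiMe3 group. This is an intramolecular Hosomi–Sakurai conjugate allylation of the kind used to close methylenecyclopentane rings onto enones with alkylaluminium halides. Ring D (C8–C15–C16–C13–C14) closes in a five-membered mode that is exo with respect to the enal C6=C8 and endo with respect to the allylsilane alkene. C8 is set by the one-atom tether C14: the side chain on C13 is cis to H9 and can reach only that face of C8 once ring C places it axial, so the C15 bridge ends cis to H9; C6 is set by protonation and equilibration of the aldehyde to the isomer with the formyl group trans to C4. The step needs 1,4- over 1,2-addition and no loss of silicon by protonation: the 1,2-mode would require a seven-membered ring, the ethylaluminium reagent scavenges protons, and the silyl cap on O13 prevents ionisation or retro-aldol cleavage at C13.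

Step 21
Reactants: 29 3,12-di-O-acetyl C7 aldehyde
Product: 30 3,12-di-O-acetyl C7 acid
Conditions: NaClO2, NaH2PO4, 2-methyl-2-butene, t-BuOH–H2O, rt
Reagents that add atoms: sodium chlorite, [Na+].[O-]Cl=O
Why: Pinnick (Lindgren) oxidation of the aldehyde to the acid with 2-methyl-2-butene as hypochlorite scavenger, which should leave the exocyclic alkene, the tertiary allylic alcohol and C6 unchanged.

Step 22
Reactants: 30 3,12-di-O-acetyl C7 acid
Product: 31 CNP0260503.1 (3β,12α,13-trihydroxy C19-gibberellin acid)
Conditions: K2CO3, MeOH–H2O, 0 °C to rt; then acidify to pH 3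
Reagents that add atoms: none
Why: Base-catalysed methanolysis of the two acetates at low temperature, mild enough to avoid retro-aldol epimerisation at C3 and opening of the lactone; acidification liberates the acid.

Compound list
1 | but-3-en-2-one (methyl vinyl ketone) | CC(=O)C=C | starting material
2 | 2-(triethylsilyloxy)buta-1,3-diene | C=CC(=C)O[Si](CC)(CC)CC | intermediate
3 | 4,4-dimethoxycyclohexa-2,5-dien-1-one (p-benzoquinone mono-dimethyl ketal) | COC1(OC)C=CC(=O)C=C1 | starting material
4 | cis-4,4-dimethoxy-6-(triethylsilyloxy)-4a,5,8,8a-tetrahydronaphthalen-1(4H)-one (C10 ketone, C7 ketal, H8 and H9 cis) | O=C1C=CC(OC)(OC)[C@H]2CC(O[Si](CC)(CC)CC)=CC[C@@H]12 | intermediate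
5 | but-3-en-1-ylmagnesium bromide | C=CCC[Mg]Br | starting material
6 | 1-(but-3-en-1-yl)-1-hydroxy derivative of 4 (C10 carbinol, butenyl cis to H9) | C=CCC[C@]1(O)C=CC(OC)(OC)[C@H]2CC(O[Si](CC)(CC)CC)=CC[C@@H]12 | intermediate
7 | C13 ketone with 12-O-triethylsilyl group (O12 cis to H9) | C=CCC[C@]1(O)C=CC(OC)(OC)[C@H]2CC(=O)[C@H](O[Si](CC)(CC)CC)C[C@@H]12 | intermediate
8 | ethyl prop-1-en-1-yl ether (E/Z mixture) | CC=COCC | starting material
9 | C10 O-(2-bromo-1-ethoxypropyl) mixed acetal of 7 | C=CCC[C@]1(OC(OCC)C(C)Br)C=CC(OC)(OC)[C@H]2CC(=O)[C@H](O[Si](CC)(CC)CC)C[C@@H]12 | intermediate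
10 | cis-fused 2-ethoxy-3-methyloxolane (O10–C19–C4–C5 ring, H5 anti to O10) | C=CCC[C@]12OC(OCC)C(C)[C@H]1CC(OC)(OC)[C@H]3CC(=O)[C@H](O[Si](CC)(CC)CC)C[C@@H]23 | intermediate
11 | 1,2,4-trioxolane (ozonide) of the 19,10-lactone | C1(OCOO1)CC[C@]12OC(=O)C(C)[C@H]1CC(OC)(OC)[C@H]3CC(=O)[C@H](O[Si](CC)(CC)CC)C[C@@H]23 | intermediate
12 | γ-lactone aldehyde (19,10-lactone, C3 aldehyde, C13 ketone, C7 dimethyl ketal) | O=CCC[C@]12OC(=O)C(C)[C@H]1CC(OC)(OC)[C@H]3CC(=O)[C@H](O[Si](CC)(CC)CC)C[C@@H]23 | intermediate
13 | ring-A aldol product (3-hydroxy, C3 epimers, C4 quaternary) | OC1CC[C@]23OC(=O)[C@@]1(C)[C@H]2CC(OC)(OC)[C@H]1CC(=O)[C@H](O[Si](CC)(CC)CC)C[C@@H]31 | intermediate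
14 | (2-bromoallyl)trimethylsilane | C[Si](C)(C)CC(Br)=C | starting material
15 | [3-(trimethylsilyl)prop-1-en-2-yl]lithium | [Li]C(=C)C[Si](C)(C)C | intermediate
16 | dichloro[3-(trimethylsilyl)prop-1-en-2-yl]cerium | Cl[Ce](Cl)C(=C)C[Si](C)(C)C | intermediate
17 | 13-hydroxy-13-[3-(trimethylsilyl)prop-1-en-2-yl] compound with 12-O-triethylsilyl group | OC1CC[C@]23OC(=O)[C@@]1(C)[C@H]2CC(OC)(OC)[C@H]1C[C@](O)(C(=C)C[Si](C)(C)C)[C@H](O[Si](CC)(CC)CC)C[C@@H]31 | intermediate
18 | 3,12,13-triol (C3 epimers, 12-epi) | OC1CC[C@]23OC(=O)[C@@]1(C)[C@H]2CC(OC)(OC)[C@H]1C[C@](O)(C(=C)C[Si](C)(C)C)[C@H](O)C[C@@H]31 | intermediate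
19 | 13-hydroxy-3,12-dione | O=C1CC[C@]23OC(=O)[C@@]1(C)[C@H]2CC(OC)(OC)[C@H]1C[C@](O)(C(=C)C[Si](C)(C)C)C(=O)C[C@@H]31 | intermediate
20 | 3β,12α,13-triol | O[C@H]1CC[C@]23OC(=O)[C@@]1(C)[C@H]2CC(OC)(OC)[C@H]1C[C@](O)(C(=C)C[Si](C)(C)C)[C@@H](O)C[C@@H]31 | intermediate
21 | 3,12-diacetate (C7 dimethyl ketal) | CC(=O)O[C@H]1CC[C@]23OC(=O)[C@@]1(C)[C@H]2CC(OC)(OC)[C@H]1C[C@](O)(C(=C)C[Si](C)(C)C)[C@@H](OC(C)=O)C[C@@H]31 | intermediate
22 | 3,12-diacetate C7 ketone | CC(=O)O[C@H]1CC[C@]23OC(=O)[C@@]1(C)[C@H]2CC(=O)[C@H]1C[C@](O)(C(=C)C[Si](C)(C)C)[C@@H](OC(C)=O)C[C@@H]31 | intermediate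
23 | C7=C8 trimethylsilyl enol ether with 13-O-trimethylsilyl group | CC(=O)O[C@H]1CC[C@]23OC(=O)[C@@]1(C)[C@H]2CC(O[Si](C)(C)C)=C1C[C@](O[Si](C)(C)C)(C(=C)C[Si](C)(C)C)[C@@H](OC(C)=O)C[C@@H]31 | intermediate
24 | 8-hydroxy-7-ketone (13-O-trimethylsilyl) | CC(=O)O[C@H]1CC[C@]23OC(=O)[C@@]1(C)[C@H]2CC(=O)C1(O)C[C@](O[Si](C)(C)C)(C(=C)C[Si](C)(C)C)[C@@H](OC(C)=O)C[C@@H]31 | intermediate
25 | 7,8-diol (13-O-trimethylsilyl) | CC(=O)O[C@H]1CC[C@]23OC(=O)[C@@]1(C)[C@H]2CC(O)C1(O)C[C@](O[Si](C)(C)C)(C(=C)C[Si](C)(C)C)[C@@H](OC(C)=O)C[C@@H]31 | intermediate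
26 | seco keto-aldehyde (C8 ketone in ring C, C7 aldehyde on the C5 side chain) | CC(=O)O[C@H]1CC[C@@]2(OC(=O)[C@@]1(C)[C@H]2CC=O)[C@@H]1C[C@H](OC(C)=O)[C@@](O[Si](C)(C)C)(C(=C)C[Si](C)(C)C)CC1=O | intermediate
27 | ring-B C6=C8 enal with 2-(trimethylsilylmethyl)allyl group on C13 (3,12-diacetate, 13-O-trimethylsilyl) | C[Si](C)(C)CC(=C)[C@@]1(O[Si](C)(C)C)CC2=C(C=O)[C@H]3[C@@]4(CC[C@H](OC(C)=O)[C@@]3(C)C(=O)O4)[C@@H]2C[C@@H]1OC(C)=O | intermediate
28 | 3,12-di-O-acetyl-13-O-trimethylsilyl C7 aldehyde with rings A–D | C=C1C[C@]23C[C@@]1(O[Si](C)(C)C)[C@@H](OC(C)=O)C[C@H]2[C@@]12CC[C@H](OC(C)=O)[C@@](C)(C(=O)O1)[C@H]2[C@@H]3C=O | intermediate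
29 | 3,12-di-O-acetyl C7 aldehyde with rings A–D | C=C1C[C@]23C[C@@]1(O)[C@@H](OC(C)=O)C[C@H]2[C@@]12CC[C@H](OC(C)=O)[C@@](C)(C(=O)O1)[C@H]2[C@@H]3C=O | intermediate
30 | 3,12-di-O-acetyl C7 acid | C=C1C[C@]23C[C@@]1(O)[C@@H](OC(C)=O)C[C@H]2[C@@]12CC[C@H](OC(C)=O)[C@@](C)(C(=O)O1)[C@H]2[C@@H]3C(=O)O | intermediate
31 | CNP0260503.1 | C=C1C[C@]23C[C@@]1(O)[C@@H](O)C[C@H]2[C@@]12CC[C@H](O)[C@@](C)(C(=O)O1)[C@H]2[C@@H]3C(=O)O | target

Total step count: 22. Longest linear sequence: 22 steps (1 to 31); 3, 5, 8 and 14 are bought.

Steps most likely to fail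

1. Step 20. What may go wrong: loss of silicon by protonation, or ionisation at C13, before the C–C bond forms; or a slow cyclisation because ring C must adopt the conformer with C10 and O12 syn-axial. Fallback: setting out from 27, the silicon is removed on purpose (CF3CO2H, CH2Cl2, 0 °C, protodesilylation, which also frees O13) to give the 13-isopropenyl enal F1. F1 is then closed by a Lewis-acid-promoted intramolecular ene reaction (Me2AlCl, CH2Cl2, −78 to 0 °C), with the enal C6=C8 as enophile and the isopropenyl group as ene component. This forms the same C8–C15 bond and the exocyclic alkene and comes back to the route at 29.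

2. Step 7. What may go wrong: sluggish or unselective oxidation of the acetal C–H, so that the alkene is cleaved while the acetal survives, or over-oxidation sets in. Fallback: the lactone is made at the right oxidation level from the start. Setting out from 7, acylation of the tertiary alcohol with 2-bromopropanoyl bromide (pyridine, DMAP) gives the 2-bromopropanoate F2. Tin-hydride radical cyclisation (Bu3SnH, AIBN, slow addition, benzene, 80 °C) gives the butenyl γ-lactone F3, and ordinary ozonolysis of F3 (O3; PPh3) comes back to the route at 12.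

3. Step 8. What may go wrong: enolisation of the aldehyde or of the C13 ketone under alkoxide conditions, leading to competing aldol or acyl-transfer pathways instead of the lactone-enolate aldol. Fallback: a regiospecific enolate without base. Setting out from 7, acylation with 2,2-dibromopropanoyl chloride gives the dibromo ester F4, and radical cyclisation with one equivalent of Bu3SnH gives the α-bromo butenyl lactone F5. Ozonolysis gives the α-bromo lactone aldehyde F6, and an intramolecular Reformatsky reaction (activated Zn, THF) closes ring A and comes back to the route at 13.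

Further compounds
F1 | step 20 | 13-isopropenyl ring-B enal (3,12-diacetate, 13-hydroxy) | CC(=C)[C@@]1(O)CC2=C(C=O)[C@H]3[C@@]4(CC[C@H](OC(C)=O)[C@@]3(C)C(=O)O4)[C@@H]2C[C@@H]1OC(C)=O
F2 | step 7 | C10 2-bromopropanoate of 7 | C=CCC[C@]1(OC(=O)C(C)Br)C=CC(OC)(OC)[C@H]2CC(=O)[C@H](O[Si](CC)(CC)CC)C[C@@H]12
F3 | step 7 | butenyl 19,10-γ-lactone | C=CCC[C@]12OC(=O)C(C)[C@H]1CC(OC)(OC)[C@H]3CC(=O)[C@H](O[Si](CC)(CC)CC)C[C@@H]23
F4 | step 8 | C10 2,2-dibromopropanoate of 7 | C=CCC[C@]1(OC(=O)C(C)(Br)Br)C=CC(OC)(OC)[C@H]2CC(=O)[C@H](O[Si](CC)(CC)CC)C[C@@H]12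
F5 | step 8 | 4-bromo butenyl 19,10-γ-lactone | C=CCC[C@]12OC(=O)C(C)(Br)[C@H]1CC(OC)(OC)[C@H]3CC(=O)[C@H](O[Si](CC)(CC)CC)C[C@@H]23
F6 | step 8 | 4-bromo γ-lactone C3 aldehyde | O=CCC[C@]12OC(=O)C(C)(Br)[C@H]1CC(OC)(OC)[C@H]3CC(=O)[C@H](O[Si](CC)(CC)CC)C[C@@H]23
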